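The route rests on making the oxolane (ring O, C14, C15, C16, C17; chain numbered from the lactone carbonyl C1) from an oxane that still contains C13. A hetero-Diels–Alder adduct of a chiral aldehyde and 1-methoxybutadiene is osmylated on its free face and becomes a pyranoside whose equatorial C14 triflate is antiperiplanar to the ring C13–O bond. On solvolysis the ring oxygen shifts from C13 to C14. One operation contracts the ring, inverts C14 to the 2,3-cis-2,5-trans pattern and releases the exocyclic sp2 carbon C13, the feature exploited, as the aldehyde for the Z-C12=C13 olefination. Propargylation (C11), alkenylchromium addition (C19), esterification and copper-mediated C7–C8 closure complete the macrolide.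

Key step: step 7

Assumption: the alkene geometries are taken literally from the SMILES (2Z,6E,8Z,12Z,20E); the temporary C5 carbinol configuration (5R) does not matter for the target because C5 ends as a ketone.

Step 1
Reactants: 1 methyl (S)-3-hydroxy-2-methylpropanoate
Product: 2 methyl (S)-3-(tert-butyldimethylsilyloxy)-2-methylpropanoate
Conditions: TBSCl, imidazole, CH2Cl2, rt
Reagents that add atoms: tert-butyldimethylsilyl chloride CC(C)(C)[Si](C)(C)Cl
Why: Standard silylation of the primary alcohol (later C19-O); the stereocentre that becomes C18 is bought in and is not touched.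

Step 2
Reactants: 2 methyl (S)-3-(tert-butyldimethylsilyloxy)-2-methylpropanoate
Product: 3 (S)-3-(tert-butyldimethylsilyloxy)-2-methylpropanal
Conditions: DIBAL-H (1.05 equiv), CH2Cl2, −78 °C; aq. potassium sodium tartrate
Reagents that add atoms: none
Why: Partial ester reduction at −78 °C stops at the aldehyde level, and the cold, non-basic work-up avoids epimerisation of the α-methyl centre.

Step 3
Reactants: 3 (S)-3-(tert-butyldimethylsilyloxy)-2-methylpropanal; 4 (E)-1-methoxybuta-1,3-diene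
Product: 5 (2S,6R)-6-[(S)-1-(tert-butyldimethylsilyloxy)propan-2-yl]-2-methoxy-5,6-dihydro-2H-pyran (2,6-cis)
Conditions: [CrCl(L)] 5 mol% (L = dianion of the Schiff base of (1R,2S)-1-aminoindan-2-ol and 3-(1-adamantyl)-2-hydroxy-5-methylbenzaldehyde), 4 Å MS, neat, rt
Reagents that add atoms: none
Why: Enantioselective hetero-Diels–Alder reaction of a mono-oxygenated diene with an aldehyde under a chiral trivalent chromium Lewis acid; endo addition to the Re face of 3, imposed by the (1R,2S) ligand, sets C17 (R) and the cis acetal centre C13 (S), and the diene terminus bonds to the carbonyl carbon for electronic reasons.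

Step 4
Reactants: 5 (2S,6R)-6-[(S)-1-(tert-butyldimethylsilyloxy)propan-2-yl]-2-methoxy-5,6-dihydro-2H-pyran
Product: 6 (2S,3S,4S,6R)-6-[(S)-1-(tert-butyldimethylsilyloxy)propan-2-yl]-2-methoxyoxane-3,4-diol
Conditions: OsO4 (2 mol%), NMO, acetone/H2O, 0 °C to rt
Reagents that add atoms: N-methylmorpholine N-oxide C[N+]1([O-])CCOCC1; water O
Why: Catalytic osmylation is a suprafacial syn-dihydroxylation and should take the ring face opposite to the cis C13-OMe and C17 side chain, which sets C14 (S) and C15 (S) as in a 4-deoxy-β-ribo-hexopyranoside.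

Step 5
Reactants: 6 (2S,3S,4S,6R)-6-[(S)-1-(tert-butyldimethylsilyloxy)propan-2-yl]-2-methoxyoxane-3,4-diol
Product: 7 (2S,3S,4S,6R)-6-[(S)-1-(tert-butyldimethylsilyloxy)propan-2-yl]-4-hydroxy-2-methoxyoxan-3-yl trifluoromethanesulfonate
Conditions: Tf2O (1.05 equiv), pyridine, CH2Cl2, −40 °C
Reagents that add atoms: trifluoromethanesulfonic anhydride O=S(=O)(OS(=O)(=O)C(F)(F)F)C(F)(F)F
Why: Regioselective sulfonylation, in which the equatorial C14-OH reacts ahead of the axial, shielded C15-OH with one equivalent of anhydride in the cold, and the cis relation of OTf and OH rules out epoxide formation.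

Step 6
Reactants: 7 (2S,3S,4S,6R)-6-[(S)-1-(tert-butyldimethylsilyloxy)propan-2-yl]-4-hydroxy-2-methoxyoxan-3-yl trifluoromethanesulfonate
Product: 8 (2S,3S,4S,6R)-6-[(S)-1-(tert-butyldimethylsilyloxy)propan-2-yl]-2,4-dimethoxyoxan-3-yl trifluoromethanesulfonate
Conditions: MeOTf, 2,6-di-tert-butyl-4-methylpyridine, CH2Cl2, 0 °C to rt
Reagents that add atoms: methyl trifluoromethanesulfonate COS(=O)(=O)C(F)(F)F
Why: O-Methylation with methyl triflate and a hindered non-nucleophilic pyridine runs without alkoxide formation, so the triflate, the acetal and the silyl ether persist and no stereocentre is touched.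

Step 7
Reactants: 8 (2S,3S,4S,6R)-6-[(S)-1-(tert-butyldimethylsilyloxy)propan-2-yl]-2,4-dimethoxyoxan-3-yl trifluoromethanesulfonate
Product: 11 (2R,3S,5R)-5-[(S)-1-(tert-butyldimethylsilyloxy)propan-2-yl]-3-methoxyoxolane-2-carbaldehyde, via oxocarbenium triflate 9 (not isolated), via methyl hemiacetal 10 (not isolated)
Conditions: NaHCO3 (3 equiv), MeCN/H2O 4:1, 45 °C; crude product used at once
Reagents that add atoms: water O
Why: In the chair with the C17 side chain, C13-OMe and C14-OTf equatorial and C15-OMe axial, the C14–OTf bond is antiperiplanar to the ring C13–O bond, so a lone pair of the ring oxygen expels triflate from the rear while the anomeric methoxy group pushes C13 out as the exocyclic oxocarbenium ion 9, which adds water to give 10 and then loses methanol to give 11. The closest known reaction type is the solvolytic ring contraction of pyranoside 2-sulfonates (and the nitrous acid deamination of 2-amino-2-deoxypyranosides) to 2,5-anhydroaldoses. The oxolane closes by an intramolecular SN2-type 1,2-shift of oxygen through a bridged three-membered oxonium transition state (formally 3-exo-tet), and the six-membered ring loses C13. C14 is the only stereocentre that changes; it is formed with inversion, so the osmylation-derived triflate dictates it, while C15, C17 and C18 are spectators, and this gives the 2,3-cis-2,5-trans oxolane. The step needs oxygen migration rather than C16 migration, external substitution or elimination: the equatorial anomeric methoxy group stabilises the charge growing at C13, attack of water at C14 next to the acetal carbon is slow, and no hydrogen lies antiperiplanar to the triflate. Bicarbonate keeps the medium near neutral so that the epimerisable β-methoxy aldehyde survives.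

Step 8
Reactants: 11 (2R,3S,5R)-5-[(S)-1-(tert-butyldimethylsilyloxy)propan-2-yl]-3-methoxyoxolane-2-carbaldehyde; 12 ethyl 2-[bis(2,2,2-trifluoroethoxy)phosphoryl]propanoate
Product: 13 ethyl (Z)-3-[(2S,3S,5R)-5-[(S)-1-(tert-butyldimethylsilyloxy)propan-2-yl]-3-methoxyoxolan-2-yl]-2-methylprop-2-enoate
Conditions: KHMDS, 18-crown-6, THF, −78 °C
Reagents that add atoms: none
Why: Still–Gennari olefination, in which the trifluoroethyl phosphonate with a dissociated potassium counter-ion eliminates under kinetic control to the (Z)-2-methylenoate (C14 cis to C11), and at −78 °C addition outruns epimerisation of 11.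

Step 9
Reactants: 13 ethyl (Z)-3-[(2S,3S,5R)-5-[(S)-1-(tert-butyldimethylsilyloxy)propan-2-yl]-3-methoxyoxolan-2-yl]-2-methylprop-2-enoate
Product: 14 (Z)-3-[(2S,3S,5R)-5-[(S)-1-(tert-butyldimethylsilyloxy)propan-2-yl]-3-methoxyoxolan-2-yl]-2-methylprop-2-en-1-ol
Conditions: DIBAL-H (2.5 equiv), CH2Cl2, −78 °C; aq. potassium sodium tartrate
Reagents that add atoms: none
Why: Excess DIBAL-H reduces the enoate 1,2 to the allylic alcohol with retention of the Z geometry, and the silyl ether and ring ethers are inert.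

Step 10
Reactants: 14 (Z)-3-[(2S,3S,5R)-5-[(S)-1-(tert-butyldimethylsilyloxy)propan-2-yl]-3-methoxyoxolan-2-yl]-2-methylprop-2-en-1-ol
Product: 15 (Z)-3-[(2S,3S,5R)-5-[(S)-1-(tert-butyldimethylsilyloxy)propan-2-yl]-3-methoxyoxolan-2-yl]-2-methylprop-2-enal
Conditions: MnO2, CH2Cl2, rt, dark
Reagents that add atoms: none
Why: MnO2 oxidises only the allylic alcohol under neutral heterogeneous conditions, which limits Z-to-E isomerisation of the enal.

Step 11
Reactants: 15 (Z)-3-[(2S,3S,5R)-5-[(S)-1-(tert-butyldimethylsilyloxy)propan-2-yl]-3-methoxyoxolan-2-yl]-2-methylprop-2-enal; 16 allenylboronic acid pinacol ester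
Product: 18 (4R,5Z)-6-[(2S,3S,5R)-5-[(S)-1-(tert-butyldimethylsilyloxy)propan-2-yl]-3-methoxyoxolan-2-yl]-5-methylhex-5-en-1-yn-4-ol, via pinacol borate ester 17 (not isolated)
Conditions: (R)-3,3'-bis(2,4,6-triisopropylphenyl)-1,1'-binaphthyl-2,2'-diyl hydrogen phosphate (10 mol%), 4 Å MS, toluene, −20 °C; aq. NaHCO3
Reagents that add atoms: none
Why: Chiral Brønsted acid catalysed propargylation with an allenylboronate through a closed six-membered SE2' transition state; the (R)-acid should direct attack to the Re face of the enal and set C11 (R) under catalyst control, the remote oxolane centres having little influence.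

Step 12
Reactants: 18 (4R,5Z)-6-[(2S,3S,5R)-5-[(S)-1-(tert-butyldimethylsilyloxy)propan-2-yl]-3-methoxyoxolan-2-yl]-5-methylhex-5-en-1-yn-4-ol
Product: 19 4-methoxybenzyl ether of 18 (C11-OPMB, 4R,5Z)
Conditions: NaH, PMBCl, Bu4NI (cat.), THF/DMF, 0 °C to rt
Reagents that add atoms: 4-methoxybenzyl chloride COc1ccc(CCl)cc1
Why: Williamson etherification of the sodium alkoxide; PMB is chosen because it survives fluoride and is removed oxidatively at the end.

Step 13
Reactants: 19 4-methoxybenzyl ether of 18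
Product: 21 1-tributylstannyl alkyne of 19, via lithium acetylide 20 (not isolated)
Conditions: n-BuLi, THF, −78 °C; Bu3SnCl, −78 °C to rt
Reagents that add atoms: tributyltin chloride CCCC[Sn](Cl)(CCCC)CCCC
Why: The terminal alkyne is by far the most acidic C–H, so lithiation at −78 °C and quenching with Bu3SnCl gives the alkynylstannane before any ether deprotonation can compete.

Step 14
Reactants: 21 1-tributylstannyl alkyne of 19
Product: 23 (1Z,4R,5Z)-1-tributylstannyl-1,5-diene (C8 stannane, C11-OPMB, C19-OTBS), via gem-stannyl zirconocene alkene 22 (not isolated)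
Conditions: Cp2Zr(H)Cl, THF, rt; H2O
Reagents that add atoms: none
Why: Hydrozirconation of a stannylalkyne is a syn addition that places zirconium geminal to tin, and selective protonolysis of the more polar C–Zr bond with retention leaves the (Z)-alkenylstannane.

Step 15
Reactants: 23 (1Z,4R,5Z)-1-tributylstannyl-1,5-diene (C19-OTBS)
Product: 24 primary alcohol (C19-OH) of 23
Conditions: TBAF, THF, 0 °C to rt
Reagents that add atoms: none
Why: Fluoride cleaves the only silyl ether, while the PMB ether, the stannane and the alkenes are inert.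

Step 16
Reactants: 24 primary alcohol (C19-OH) of 23
Product: 25 (R)-2-[(2R,4S,5S)-oxolan-2-yl]propanal bearing the C8–C13 stannyl diene chain (C19 aldehyde)
Conditions: Dess–Martin periodinane, NaHCO3, CH2Cl2, 0 °C
Reagents that add atoms: none
Why: Buffered Dess–Martin oxidation gives the α-methyl aldehyde under mild conditions that avoid epimerisation at C18 and protodestannylation.

Step 17
Reactants: 26 (E)-but-2-en-1-ol
Product: 27 [(2R,3R)-3-methyloxiran-2-yl]methanol
Conditions: Ti(OiPr)4 (5 mol%), D-(−)-diisopropyl tartrate (6 mol%), t-BuOOH, 4 Å MS, CH2Cl2, −20 °C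
Reagents that add atoms: tert-butyl hydroperoxide CC(C)(C)OO
Why: Sharpless asymmetric epoxidation, in which the D-(−)-tartrate titanium catalyst delivers oxygen to the face of the (E)-allylic alcohol that gives the (2R,3R)-epoxide (C22, C23), and the trans geometry follows from the E-alkene.

Step 18
Reactants: 27 [(2R,3R)-3-methyloxiran-2-yl]methanol
Product: 28 (2S,3R)-3-methyloxirane-2-carbaldehyde
Conditions: TEMPO (10 mol%), PhI(OAc)2, CH2Cl2, rt; used as a solution
Reagents that add atoms: none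
Why: The oxoammonium oxidation stops at the aldehyde under nearly neutral conditions that spare the epoxide and its two stereocentres.

Step 19
Reactants: 28 (2S,3R)-3-methyloxirane-2-carbaldehyde
Product: 29 (2R,3R)-2-[(E)-2-iodoethenyl]-3-methyloxirane
Conditions: CrCl2, CHI3, THF, 0 °C
Reagents that add atoms: iodoform IC(I)I
Why: Takai olefination with the geminal dichromium reagent from CHI3 and CrCl2 converts the aldehyde into the (E)-alkenyl iodide and tolerates the epoxide.

Step 20
Reactants: 25 C19 aldehyde; 29 (2R,3R)-2-[(E)-2-iodoethenyl]-3-methyloxirane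
Product: 31 (19R)-allylic alcohol with the (E)-vinyl epoxide side chain (C8 Z-stannane, C11-OPMB), via alkenylchromium dichloride 30 (not isolated)
Conditions: CrCl2, NiCl2 (1 mol%), DMSO, rt
Reagents that add atoms: none
Why: Nozaki–Hiyama–Kishi reaction, in which nickel-catalysed formation of 30 tolerates epoxide, stannane and PMB ether, and Felkin–Anh attack on 25, reinforced by 1,3-anti induction from the C17 ring oxygen, should set C19 (R) (18,19-syn, 17,19-anti).

Step 21
Reactants: 32 prop-2-yn-1-ol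
Product: 34 (E)-3-iodo-2-methylprop-2-en-1-ol, via alkenylalane 33 (not isolated)
Conditions: AlMe3, Cp2ZrCl2 (25 mol%), CH2Cl2, 0 °C to rt; I2, THF, −30 °C; aq. K2CO3
Reagents that add atoms: trimethylaluminium C[Al](C)C; iodine II
Why: Zirconium-catalysed (Negishi) carboalumination adds methyl and aluminium syn with aluminium at the terminus, and iodinolysis with retention gives the (E)-iodide.

Step 22
Reactants: 34 (E)-3-iodo-2-methylprop-2-en-1-ol
Product: 35 (E)-3-iodo-2-methylprop-2-enal
Conditions: MnO2, CH2Cl2, rt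
Reagents that add atoms: none
Why: Selective allylic oxidation under neutral conditions keeps the alkenyl iodide and its geometry.

Step 23
Reactants: 36 (R)-4-benzyl-3-propanoyl-1,3-oxazolidin-2-one; 35 (E)-3-iodo-2-methylprop-2-enal
Product: 38 (R)-4-benzyl-3-[(2R,3R,4E)-3-hydroxy-5-iodo-2,4-dimethylpent-4-enoyl]-1,3-oxazolidin-2-one, via dibutylboron Z-enolate 37 (not isolated)
Conditions: Bu2BOTf, Et3N, CH2Cl2, −78 to 0 °C; 35, −78 °C; H2O2, MeOH, pH 7 buffer
Reagents that add atoms: none
Why: Evans syn-aldol reaction, in which the (Z)-boron enolate reacts through a Zimmerman–Traxler chair on the face left open by the (R)-benzyl auxiliary and so sets C4 and the temporary C5 carbinol.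

Step 24
Reactants: 38 (R)-4-benzyl-3-[(2R,3R,4E)-3-hydroxy-5-iodo-2,4-dimethylpent-4-enoyl]-1,3-oxazolidin-2-one
Product: 39 triethylsilyl ether of 38
Conditions: TESOTf, 2,6-lutidine, CH2Cl2, −78 to 0 °C
Reagents that add atoms: triethylsilyl trifluoromethanesulfonate CC[Si](CC)(CC)OS(=O)(=O)C(F)(F)F
Why: Silylation with the triflate and a weak base avoids retro-aldol cleavage, and a TES ether at this later dienylic position is what the final oxidation needs.

Step 25
Reactants: 39 triethylsilyl ether of 38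
Product: 40 (2S,3R,4E)-5-iodo-2,4-dimethyl-3-(triethylsilyloxy)pent-4-en-1-ol
Conditions: LiBH4, MeOH (1 equiv), Et2O, 0 °C
Reagents that add atoms: none
Why: Reductive cleavage of the imide frees the auxiliary and gives the primary alcohol without touching C4, the alkenyl iodide or the silyl ether.

Step 26
Reactants: 40 (2S,3R,4E)-5-iodo-2,4-dimethyl-3-(triethylsilyloxy)pent-4-en-1-ol
Product: 41 (2R,3R,4E)-5-iodo-2,4-dimethyl-3-(triethylsilyloxy)pent-4-enal
Conditions: Dess–Martin periodinane, NaHCO3, CH2Cl2, 0 °C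
Reagents that add atoms: none
Why: Buffered Dess–Martin oxidation gives the α-chiral aldehyde without epimerisation or β-elimination of the silyloxy group.

Step 27
Reactants: 41 (2R,3R,4E)-5-iodo-2,4-dimethyl-3-(triethylsilyloxy)pent-4-enal; 12 ethyl 2-[bis(2,2,2-trifluoroethoxy)phosphoryl]propanoate
Product: 42 ethyl (2Z,4S,5R,6E)-7-iodo-2,4,6-trimethyl-5-(triethylsilyloxy)hepta-2,6-dienoate
Conditions: KHMDS, 18-crown-6, THF, −78 °C
Reagents that add atoms: none
Why: A second Still–Gennari olefination gives the (Z)-C2=C3 enoate under kinetic control, and the cold conditions preserve C4.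

Step 28
Reactants: 42 ethyl (2Z,4S,5R,6E)-7-iodo-2,4,6-trimethyl-5-(triethylsilyloxy)hepta-2,6-dienoate
Product: 43 (2Z,4S,5R,6E)-7-iodo-2,4,6-trimethyl-5-(triethylsilyloxy)hepta-2,6-dienoic acid
Conditions: LiOH, THF/MeOH/H2O, 35 °C; 1 M HCl to pH 4, 0 °C
Reagents that add atoms: lithium hydroxide [Li+].[OH-]
Why: Saponification of the ethyl ester is safe here because C5 is still a silyl ether, so C4 is not activated by a ketone, and the hindered secondary TES ether withstands hydroxide.

Step 29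
Reactants: 31 (19R)-allylic alcohol; 43 (2Z,4S,5R,6E)-7-iodo-2,4,6-trimethyl-5-(triethylsilyloxy)hepta-2,6-dienoic acid
Product: 44 seco ester (C19 ester of 31 with 43; C8 Z-stannane, C7 E-iodide)
Conditions: 2-methyl-6-nitrobenzoic anhydride, DMAP, Et3N, CH2Cl2, rt
Reagents that add atoms: none
Why: Shiina esterification acylates the only free hydroxyl at room temperature with retention at C19, and the α-methyl and branched γ-carbon of the acid slow the conjugate addition of DMAP that would isomerise the Z-enoate.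

Step 30
Reactants: 44 seco ester
Product: 45 protected macrolide (C5-OTES, C11-OPMB; 2Z,6E,8Z,12Z,20E)
Conditions: copper thiophene-2-carboxylate (CuTC, 5 equiv), NMP, rt, 1 mM
Reagents that add atoms: none
Why: Copper-mediated Stille-type coupling (tin-to-copper exchange, then coupling with the alkenyl iodide) proceeds with retention at both sp2 carbons and closes the 20-membered ring at C7–C8 under neutral conditions without zerovalent palladium, which would ionise the vinyl epoxide and the allylic ester.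

Step 31
Reactants: 45 protected macrolide
Product: 47 target CNP0117824.2, via C11 alcohol 46 (not isolated)
Conditions: DDQ (4 equiv), CH2Cl2/pH 7 phosphate buffer 10:1, 0 °C to rt
Reagents that add atoms: none
Why: DDQ abstracts hydride from the two most electron-rich C–H bonds, the PMB benzylic one (oxidative PMB cleavage) and the dienylic C5–H of the silyl ether (known oxidation of allylic and dienylic silyl ethers to enones), so the C5 ketone appears without a free δ-hydroxy Z-enoate that could translactonise and under non-basic conditions that spare the labile C4 centre and the epoxide.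

Compound list
1 | methyl (S)-3-hydroxy-2-methylpropanoate | COC(=O)[C@@H](C)CO | starting material
2 | methyl (S)-3-(tert-butyldimethylsilyloxy)-2-methylpropanoate | COC(=O)[C@@H](C)CO[Si](C)(C)C(C)(C)C | intermediate
3 | (S)-3-(tert-butyldimethylsilyloxy)-2-methylpropanal | O=C[C@@H](C)CO[Si](C)(C)C(C)(C)C | intermediate
4 | (E)-1-methoxybuta-1,3-diene | CO/C=C/C=C | starting material
5 | (2S,6R)-6-[(S)-1-(tert-butyldimethylsilyloxy)propan-2-yl]-2-methoxy-5,6-dihydro-2H-pyran | CO[C@@H]1C=CC[C@@H](O1)[C@@H](C)CO[Si](C)(C)C(C)(C)C | intermediate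
6 | (2S,3S,4S,6R)-6-[(S)-1-(tert-butyldimethylsilyloxy)propan-2-yl]-2-methoxyoxane-3,4-diol | CO[C@@H]1[C@@H](O)[C@@H](O)C[C@@H](O1)[C@@H](C)CO[Si](C)(C)C(C)(C)C | intermediate
7 | (2S,3S,4S,6R)-6-[(S)-1-(tert-butyldimethylsilyloxy)propan-2-yl]-4-hydroxy-2-methoxyoxan-3-yl trifluoromethanesulfonate | CO[C@@H]1[C@@H](OS(=O)(=O)C(F)(F)F)[C@@H](O)C[C@@H](O1)[C@@H](C)CO[Si](C)(C)C(C)(C)C | intermediate
8 | (2S,3S,4S,6R)-6-[(S)-1-(tert-butyldimethylsilyloxy)propan-2-yl]-2,4-dimethoxyoxan-3-yl trifluoromethanesulfonate | CO[C@@H]1[C@@H](OS(=O)(=O)C(F)(F)F)[C@@H](OC)C[C@@H](O1)[C@@H](C)CO[Si](C)(C)C(C)(C)C | intermediate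
9 | exocyclic O-methyl oxocarbenium triflate of the contracted oxolane | C[O+]=C[C@@H]1O[C@H](C[C@@H]1OC)[C@@H](C)CO[Si](C)(C)C(C)(C)C.[O-]S(=O)(=O)C(F)(F)F | intermediate
10 | methyl hemiacetal of aldehyde 11 (hemiacetal carbon undefined) | COC(O)[C@@H]1O[C@H](C[C@@H]1OC)[C@@H](C)CO[Si](C)(C)C(C)(C)C | intermediate
11 | (2R,3S,5R)-5-[(S)-1-(tert-butyldimethylsilyloxy)propan-2-yl]-3-methoxyoxolane-2-carbaldehyde | O=C[C@@H]1O[C@H](C[C@@H]1OC)[C@@H](C)CO[Si](C)(C)C(C)(C)C | intermediate
12 | ethyl 2-[bis(2,2,2-trifluoroethoxy)phosphoryl]propanoate | CCOC(=O)C(C)P(=O)(OCC(F)(F)F)OCC(F)(F)F | starting material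
13 | ethyl (Z)-3-[(2S,3S,5R)-5-[(S)-1-(tert-butyldimethylsilyloxy)propan-2-yl]-3-methoxyoxolan-2-yl]-2-methylprop-2-enoate | CCOC(=O)C(/C)=C\[C@@H]1O[C@H](C[C@@H]1OC)[C@@H](C)CO[Si](C)(C)C(C)(C)C | intermediate
14 | (Z)-3-[(2S,3S,5R)-5-[(S)-1-(tert-butyldimethylsilyloxy)propan-2-yl]-3-methoxyoxolan-2-yl]-2-methylprop-2-en-1-ol | OCC(/C)=C\[C@@H]1O[C@H](C[C@@H]1OC)[C@@H](C)CO[Si](C)(C)C(C)(C)C | intermediate
15 | (Z)-3-[(2S,3S,5R)-5-[(S)-1-(tert-butyldimethylsilyloxy)propan-2-yl]-3-methoxyoxolan-2-yl]-2-methylprop-2-enal | O=CC(/C)=C\[C@@H]1O[C@H](C[C@@H]1OC)[C@@H](C)CO[Si](C)(C)C(C)(C)C | intermediate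
16 | allenylboronic acid pinacol ester | C=C=CB1OC(C)(C)C(C)(C)O1 | starting material
17 | pinacol borate ester of alcohol 18 | C#CC[C@@H](OB1OC(C)(C)C(C)(C)O1)C(/C)=C\[C@@H]1O[C@H](C[C@@H]1OC)[C@@H](C)CO[Si](C)(C)C(C)(C)C | intermediate
18 | (4R,5Z)-6-[(2S,3S,5R)-5-[(S)-1-(tert-butyldimethylsilyloxy)propan-2-yl]-3-methoxyoxolan-2-yl]-5-methylhex-5-en-1-yn-4-ol | C#CC[C@@H](O)C(/C)=C\[C@@H]1O[C@H](C[C@@H]1OC)[C@@H](C)CO[Si](C)(C)C(C)(C)C | intermediate
19 | 4-methoxybenzyl ether of 18 (C11-OPMB) | C#CC[C@@H](OCc1ccc(OC)cc1)C(/C)=C\[C@@H]1O[C@H](C[C@@H]1OC)[C@@H](C)CO[Si](C)(C)C(C)(C)C | intermediate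
20 | lithium acetylide of 19 | [Li]C#CC[C@@H](OCc1ccc(OC)cc1)C(/C)=C\[C@@H]1O[C@H](C[C@@H]1OC)[C@@H](C)CO[Si](C)(C)C(C)(C)C | intermediate
21 | 1-tributylstannyl alkyne of 19 | CCCC[Sn](CCCC)(CCCC)C#CC[C@@H](OCc1ccc(OC)cc1)C(/C)=C\[C@@H]1O[C@H](C[C@@H]1OC)[C@@H](C)CO[Si](C)(C)C(C)(C)C | intermediate
22 | 1-tributylstannyl-1-(chlorozirconocenyl)alkene from 21 (Sn cis to C10) | CCCC[Sn](CCCC)(CCCC)/C([Zr](Cl)(C1C=CC=C1)C1C=CC=C1)=C\C[C@@H](OCc1ccc(OC)cc1)C(/C)=C\[C@@H]1O[C@H](C[C@@H]1OC)[C@@H](C)CO[Si](C)(C)C(C)(C)C | intermediate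
23 | (1Z,4R,5Z)-1-tributylstannyl-1,5-diene (C8 stannane, C11-OPMB, C19-OTBS) | CCCC[Sn](CCCC)(CCCC)/C=C\C[C@@H](OCc1ccc(OC)cc1)C(/C)=C\[C@@H]1O[C@H](C[C@@H]1OC)[C@@H](C)CO[Si](C)(C)C(C)(C)C | intermediate
24 | primary alcohol (C19-OH) of 23 | CCCC[Sn](CCCC)(CCCC)/C=C\C[C@@H](OCc1ccc(OC)cc1)C(/C)=C\[C@@H]1O[C@H](C[C@@H]1OC)[C@@H](C)CO | intermediate
25 | C19 aldehyde, (18R)-2-(oxolanyl)propanal with the stannyl diene chain | CCCC[Sn](CCCC)(CCCC)/C=C\C[C@@H](OCc1ccc(OC)cc1)C(/C)=C\[C@@H]1O[C@H](C[C@@H]1OC)[C@@H](C)C=O | intermediate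
26 | (E)-but-2-en-1-ol | C/C=C/CO | starting material
27 | [(2R,3R)-3-methyloxiran-2-yl]methanol | OC[C@H]1O[C@@H]1C | intermediate
28 | (2S,3R)-3-methyloxirane-2-carbaldehyde | O=C[C@H]1O[C@@H]1C | intermediate
29 | (2R,3R)-2-[(E)-2-iodoethenyl]-3-methyloxirane | I/C=C/[C@H]1O[C@@H]1C | intermediate
30 | (E)-alkenylchromium dichloride from 29 | Cl[Cr](Cl)/C=C/[C@H]1O[C@@H]1C | intermediate
31 | (19R)-allylic alcohol with (20E)-vinyl (22R,23R)-epoxide, C8 Z-stannane, C11-OPMB | CCCC[Sn](CCCC)(CCCC)/C=C\C[C@@H](OCc1ccc(OC)cc1)C(/C)=C\[C@@H]1O[C@H](C[C@@H]1OC)[C@@H](C)[C@H](O)/C=C/[C@H]1O[C@@H]1C | intermediate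
32 | prop-2-yn-1-ol | C#CCO | starting material
33 | (E)-alkenylalane, O-dimethylaluminium alkoxide | C[Al](C)OC/C(C)=C/[Al](C)C | intermediate
34 | (E)-3-iodo-2-methylprop-2-en-1-ol | OC/C(C)=C/I | intermediate
35 | (E)-3-iodo-2-methylprop-2-enal | O=C/C(C)=C/I | intermediate
36 | (R)-4-benzyl-3-propanoyl-1,3-oxazolidin-2-one | CCC(=O)N1[C@H](Cc2ccccc2)COC1=O | starting material
37 | (Z)-dibutylboron enolate of 36 | C/C=C(\OB(CCCC)CCCC)N1[C@H](Cc2ccccc2)COC1=O | intermediate
38 | (R)-4-benzyl-3-[(2R,3R,4E)-3-hydroxy-5-iodo-2,4-dimethylpent-4-enoyl]-1,3-oxazolidin-2-one | O=C1OC[C@@H](Cc2ccccc2)N1C(=O)[C@H](C)[C@@H](O)/C(C)=C/I | intermediate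
39 | triethylsilyl ether of 38 | O=C1OC[C@@H](Cc2ccccc2)N1C(=O)[C@H](C)[C@@H](O[Si](CC)(CC)CC)/C(C)=C/I | intermediate
40 | (2S,3R,4E)-5-iodo-2,4-dimethyl-3-(triethylsilyloxy)pent-4-en-1-ol | OC[C@H](C)[C@@H](O[Si](CC)(CC)CC)/C(C)=C/I | intermediate
41 | (2R,3R,4E)-5-iodo-2,4-dimethyl-3-(triethylsilyloxy)pent-4-enal | O=C[C@H](C)[C@@H](O[Si](CC)(CC)CC)/C(C)=C/I | intermediate
42 | ethyl (2Z,4S,5R,6E)-7-iodo-2,4,6-trimethyl-5-(triethylsilyloxy)hepta-2,6-dienoate | CCOC(=O)C(/C)=C\[C@H](C)[C@@H](O[Si](CC)(CC)CC)/C(C)=C/I | intermediate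
43 | (2Z,4S,5R,6E)-7-iodo-2,4,6-trimethyl-5-(triethylsilyloxy)hepta-2,6-dienoic acid | OC(=O)C(/C)=C\[C@H](C)[C@@H](O[Si](CC)(CC)CC)/C(C)=C/I | intermediate
44 | seco ester, C19 ester of 31 with 43 | CCCC[Sn](CCCC)(CCCC)/C=C\C[C@@H](OCc1ccc(OC)cc1)C(/C)=C\[C@@H]1O[C@H](C[C@@H]1OC)[C@@H](C)[C@H](OC(=O)C(/C)=C\[C@H](C)[C@@H](O[Si](CC)(CC)CC)/C(C)=C/I)/C=C/[C@H]1O[C@@H]1C | intermediate
45 | protected macrolide, (5R)-OTES, (11R)-OPMB, 2Z,6E,8Z,12Z,20E | CO[C@H]1C[C@H]2O[C@H]1/C=C(/C)[C@H](OCc1ccc(OC)cc1)C/C=C\C=C(/C)[C@H](O[Si](CC)(CC)CC)[C@@H](C)/C=C(/C)C(=O)O[C@H](/C=C/[C@H]1O[C@@H]1C)[C@@H]2C | intermediate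
46 | macrolide with free C11-OH and C5-OTES | CO[C@H]1C[C@H]2O[C@H]1/C=C(/C)[C@H](O)C/C=C\C=C(/C)[C@H](O[Si](CC)(CC)CC)[C@@H](C)/C=C(/C)C(=O)O[C@H](/C=C/[C@H]1O[C@@H]1C)[C@@H]2C | intermediate
47 | CNP0117824.2 | CO[C@H]1C[C@H]2O[C@H]1/C=C(/C)[C@H](O)C/C=C\C=C(/C)C(=O)[C@@H](C)/C=C(/C)C(=O)O[C@H](/C=C/[C@H]1O[C@@H]1C)[C@@H]2C | target

Total step count: 31. Longest linear sequence: 20 steps (steps 1–16, 20, 29, 30, 31).

Steps most likely to fail

Step 7. Migration of C16 instead of the ring oxygen may compete. The warm, weakly basic medium may also epimerise C14 or eliminate methanol from the β-methoxy aldehyde. The fallback moves the contraction to the ester oxidation level and to an open-chain displacement. It sets out from 5. Aqueous PPTS hydrolysis gives the lactol F1 and MnO2 gives the 5,6-dihydropyran-2-one F2. OsO4/NMO, attacking anti to the C17 side chain, gives the cis-diol lactone F3. Tf2O/pyridine gives the α-triflate F4, since the α-hydroxyl is the more acidic and the equatorial one. MeOTf with 2,6-di-tert-butyl-4-methylpyridine gives the methyl ether F5. K2CO3 in MeOH at −20 °C then opens the lactone, and the freed C17 alkoxide displaces the triflate (5-exo-tet, inversion at C14) to give the oxolane methyl ester F6. This six-to-five contraction is known for α-triflyloxy δ-lactones. DIBAL-H at −78 °C brings the sequence back to 11.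

Step 3. The cycloaddition may stall with this α-branched, unactivated aldehyde. Facial selectivity may also be poor, because the catalyst has to override the Felkin preference of 3. The fallback builds the six-membered ring by allylation and metathesis. It sets out from 3. Allylboration with the reagent from (+)-Ipc2BOMe and allylMgBr (Re-face attack) gives the homoallylic alcohol F7. Acryloyl chloride/Et3N gives the acrylate F8. The second-generation Grubbs catalyst closes F8 to the lactone F2 described above. The sequence F3, F4, F5, F6 then returns to the route at 11.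

Step 31. Hydride abstraction at C5 may be slow in the macrocycle, so that long exposure to DDQ over-oxidises the freed C11 allylic alcohol or degrades the diene. The fallback separates deprotection and oxidation. It sets out from 45. HF·pyridine buffered with pyridine (THF, 0 °C) removes the TES group to give the C5 alcohol F9. This is oxidised at once with Dess–Martin periodinane/NaHCO3 to the C5 ketone PMB ether F10, to forestall translactonisation. DDQ (1.2 equiv, pH 7 buffer, 0 °C) then cleaves only the PMB ether and returns to the route at 47.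

Further compounds
F1 | step 7 | (6R)-6-[(S)-1-(tert-butyldimethylsilyloxy)propan-2-yl]-5,6-dihydro-2H-pyran-2-ol (anomeric mixture) | OC1C=CC[C@@H](O1)[C@@H](C)CO[Si](C)(C)C(C)(C)C
F2 | step 7 | (R)-6-[(S)-1-(tert-butyldimethylsilyloxy)propan-2-yl]-5,6-dihydro-2H-pyran-2-one | O=C1C=CC[C@@H](O1)[C@@H](C)CO[Si](C)(C)C(C)(C)C
F3 | step 7 | (3S,4S,6R)-6-[(S)-1-(tert-butyldimethylsilyloxy)propan-2-yl]-3,4-dihydroxyoxan-2-one | O=C1[C@@H](O)[C@@H](O)C[C@@H](O1)[C@@H](C)CO[Si](C)(C)C(C)(C)C
F4 | step 7 | (3S,4S,6R)-6-[(S)-1-(tert-butyldimethylsilyloxy)propan-2-yl]-4-hydroxy-2-oxooxan-3-yl trifluoromethanesulfonate | O=C1[C@@H](OS(=O)(=O)C(F)(F)F)[C@@H](O)C[C@@H](O1)[C@@H](C)CO[Si](C)(C)C(C)(C)C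
F5 | step 7 | (3S,4S,6R)-6-[(S)-1-(tert-butyldimethylsilyloxy)propan-2-yl]-4-methoxy-2-oxooxan-3-yl trifluoromethanesulfonate | O=C1[C@@H](OS(=O)(=O)C(F)(F)F)[C@@H](OC)C[C@@H](O1)[C@@H](C)CO[Si](C)(C)C(C)(C)C
F6 | step 7 | methyl (2R,3S,5R)-5-[(S)-1-(tert-butyldimethylsilyloxy)propan-2-yl]-3-methoxyoxolane-2-carboxylate | COC(=O)[C@@H]1O[C@H](C[C@@H]1OC)[C@@H](C)CO[Si](C)(C)C(C)(C)C
F7 | step 3 | (2S,3R)-1-(tert-butyldimethylsilyloxy)-2-methylhex-5-en-3-ol | C=CC[C@@H](O)[C@@H](C)CO[Si](C)(C)C(C)(C)C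
F8 | step 3 | (2S,3R)-1-(tert-butyldimethylsilyloxy)-2-methylhex-5-en-3-yl prop-2-enoate | C=CC[C@@H](OC(=O)C=C)[C@@H](C)CO[Si](C)(C)C(C)(C)C
F9 | step 31 | macrolide with free (5R)-OH and C11-OPMB | CO[C@H]1C[C@H]2O[C@H]1/C=C(/C)[C@H](OCc1ccc(OC)cc1)C/C=C\C=C(/C)[C@H](O)[C@@H](C)/C=C(/C)C(=O)O[C@H](/C=C/[C@H]1O[C@@H]1C)[C@@H]2C
F10 | step 31 | C11 4-methoxybenzyl ether of the target (C5 ketone) | CO[C@H]1C[C@H]2O[C@H]1/C=C(/C)[C@H](OCc1ccc(OC)cc1)C/C=C\C=C(/C)C(=O)[C@@H](C)/C=C(/C)C(=O)O[C@H](/C=C/[C@H]1O[C@@H]1C)[C@@H]2C
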